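**Retrosynthetic overview**

1. The strategy rests on the pyranone ring of the chroman-4-one (O1–C2–C3–C4–C4a–C8a). C4 is an aryl ketone carbon bonded to C3, and C2 is a benzylic carbon carrying O1 and the 4-hydroxyphenyl group. With a hydroxyl placed on C3, the C3–C4 bond becomes the acyloin bond between a salicylaldehyde carbon and the carbonyl of an α-aryloxy deoxybenzoin.
2. Disconnections in order: the five MOM ethers; the chalcone C=C, by cross-metathesis into styrene 17 and aryl vinyl ketone 20; C3–H back to C3–OH and vinyl back to bromine (ketol 15); then C3–C4, by a carbene-catalysed crossed benzoin of keto aldehyde 14 in which the base-labile ether carbon (future C2) is resolved dynamically.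
3. Keto aldehyde 14 is cut at the O1–C2 ether bond into phenol 13 and α-bromo ketone 11. Deoxybenzoin 9 comes from Weinreb amide 3 and benzylic Grignard reagent 8.
4. Ring order: the four benzene rings are bought; the pyranone ring is the only ring made (step 9).
5. No base is allowed to meet the molecule once C3 carries hydrogen, because the C3 enolate would expel O1, open the ring and erase C2. The vinyl group is therefore introduced while C3 is quaternary (step 10) and the enone is completed by base-free metathesis (step 15).

Key step: step 9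

Assumption: the sense of induction of the aminoindanol-derived triazolium catalyst on this new substrate cannot be predicted with confidence, so the catalyst antipode that delivers (2S)-15 is to be fixed in a test cyclisation; either C3 epimer of 15 is acceptable, since C3 is re-set in step 11.

**Route**

Step 1
Reactants: 1 5-bromosalicylic acid
Product: 2 5-bromo-2-hydroxy-N-methoxy-N-methylbenzamide
Conditions: MeNHOMe·HCl, EDC·HCl, HOBt, iPr2NEt, CH2Cl2, 0 °C to rt
Reagents that add atoms: N,O-dimethylhydroxylamine hydrochloride, CNOC.Cl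
Why: Carbodiimide amide coupling, in which the hydroxybenzotriazole ester of the acid should be taken up by the hydroxylamine nitrogen much faster than by the hydrogen-bonded ortho-phenol, so that no phenol protection is needed.

Step 2
Reactants: 2 5-bromo-2-hydroxy-N-methoxy-N-methylbenzamide
Product: 3 5-bromo-N-methoxy-2-(methoxymethoxy)-N-methylbenzamide
Conditions: MOMCl, iPr2NEt, CH2Cl2, 0 °C to rt
Reagents that add atoms: chloromethyl methyl ether, COCCl
Why: Williamson-type O-alkylation of the phenol with the highly reactive α-chloro ether masks the acidic OH before the Grignard addition.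

Step 3
Reactants: 4 4-hydroxybenzyl alcohol
Product: 5 [4-(methoxymethoxy)phenyl]methanol
Conditions: MOMCl (1.05 equiv), K2CO3, acetone, 0 °C to rt
Reagents that add atoms: chloromethyl methyl ether, COCCl
Why: Chemoselective Williamson etherification, since K2CO3 ionises only the phenol and the phenoxide outcompetes the neutral benzylic alcohol for the chloride.

Step 4
Reactants: 5 [4-(methoxymethoxy)phenyl]methanol
Product: 7 1-(chloromethyl)-4-(methoxymethoxy)benzene, via 4-(methoxymethoxy)benzyl methanesulfonate 6 (not isolated)
Conditions: MsCl, Et3N, THF, 0 °C; then LiCl, rt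
Reagents that add atoms: lithium chloride, [Li+].[Cl-]
Why: Sulfonylation followed by SN2 displacement with chloride (Finkelstein type) at the activated benzylic carbon should give the chloride under non-acidic conditions that leave the MOM acetal intact.

Step 5
Reactants: 7 1-(chloromethyl)-4-(methoxymethoxy)benzene; 3 5-bromo-N-methoxy-2-(methoxymethoxy)-N-methylbenzamide
Product: 9 1-[5-bromo-2-(methoxymethoxy)phenyl]-2-[4-(methoxymethoxy)phenyl]ethan-1-one, via [4-(methoxymethoxy)benzyl]magnesium chloride 8 (not isolated)
Conditions: Mg (excess), Et2O, 0 °C, slow addition of 7; then 3, THF, −20 to 0 °C; aq. NH4Cl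
Reagents that add atoms: none
Why: Weinreb ketone synthesis, in which the benzylic Grignard reagent adds only once because the magnesium chelate of the tetrahedral adduct survives until the quench, and the aryl bromide does not exchange with a benzylic Grignard reagent at this temperature.

Step 6
Reactants: 9 1-[5-bromo-2-(methoxymethoxy)phenyl]-2-[4-(methoxymethoxy)phenyl]ethan-1-one
Product: 11 racemic 2-bromo-1-[5-bromo-2-(methoxymethoxy)phenyl]-2-[4-(methoxymethoxy)phenyl]ethan-1-one, via trimethylsilyl enol ether 10 (not isolated)
Conditions: LiN(SiMe3)2, Me3SiCl, THF, −78 °C; then N-bromosuccinimide, −78 to 0 °C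
Reagents that add atoms: N-bromosuccinimide, O=C1CCC(=O)N1Br
Why: α-Bromination of a ketone through its silyl enol ether is neutral, so it avoids both the HBr of direct bromination (MOM loss) and the over-bromination of a free enolate; the new stereocentre is formed racemic and needs no control.

Step 7
Reactants: 12 2,4-dihydroxybenzaldehyde
Product: 13 2-hydroxy-4-(methoxymethoxy)benzaldehyde
Conditions: MOMCl (1.05 equiv), K2CO3, acetone, 0 °C to rt
Reagents that add atoms: chloromethyl methyl ether, COCCl
Why: Regioselective Williamson etherification, because the 2-hydroxyl is held in a hydrogen bond to the formyl group and is the poorer nucleophile, so one equivalent of the chloride should go to the 4-hydroxyl.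

Step 8
Reactants: 11 racemic 2-bromo-1-[5-bromo-2-(methoxymethoxy)phenyl]-2-[4-(methoxymethoxy)phenyl]ethan-1-one; 13 2-hydroxy-4-(methoxymethoxy)benzaldehyde
Product: 14 racemic 2-{2-[5-bromo-2-(methoxymethoxy)phenyl]-1-[4-(methoxymethoxy)phenyl]-2-oxoethoxy}-4-(methoxymethoxy)benzaldehyde
Conditions: K2CO3, acetone, rt
Reagents that add atoms: none
Why: Williamson ether synthesis (SN2) at an α-keto benzylic bromide, a strongly activated electrophile for the phenoxide, with K2CO3 at room temperature mild enough to hold back aldol chemistry of the product; the ether carbon is formed racemic, as the dynamic resolution requires.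

Step 9
Reactants: 14 racemic 2-{2-[5-bromo-2-(methoxymethoxy)phenyl]-1-[4-(methoxymethoxy)phenyl]-2-oxoethoxy}-4-(methoxymethoxy)benzaldehyde
Product: 15 (2S,3R)-3-[5-bromo-2-(methoxymethoxy)phenyl]-3-hydroxy-7-(methoxymethoxy)-2-[4-(methoxymethoxy)phenyl]chroman-4-one
Conditions: (5aS,10bR)-2-(pentafluorophenyl)-5a,10b-dihydro-4H,6H-indeno[2,1-b][1,2,4]triazolo[4,3-d][1,4]oxazin-2-ium tetrafluoroborate or its (5aR,10bS) antipode (15 mol %), DBU (30 mol %), toluene, rt, argon
Reagents that add atoms: none
Why: Proposed new method: the triazolylidene freed by DBU adds to the aldehyde and, after proton transfer, the Breslow intermediate attacks the tethered aryl ketone through its acyl-anion carbon (future C4) in a 6-exo-trig closure that forms C3–C4 and the pyranone ring, after which the carbene is expelled from the ketol. The closest known reactions are the triazolylidene-catalysed intramolecular crossed benzoin of 2-(2-oxoalkoxy)benzaldehydes to 3-hydroxychroman-4-ones and the dynamic kinetic cross-benzoin of ketones bearing a base-labile α-stereocentre; their combination on an α-aryl-α-aryloxy ketone is what is new. The ether carbon is benzylic, oxygen-substituted and α to the ketone, so DBU should interconvert its enantiomers through the enolate, and it is frozen once cyclisation has turned the neighbouring carbonyl carbon into the quaternary C3. C3 is set by the catalyst, whose indane wall leaves one face of the ketone open to the Breslow carbon, and C2 follows from C3 through the chair-like transition state, in which the 4-(methoxymethoxy)phenyl group should sit pseudo-equatorial, so that only one enantiomer of 14 is matched. The step needs enantiomer selection at C2 and benzoin over aldol: the first rests on this relay and on racemisation being faster than ring closure, the second on the reversibility of the 5-exo aldol addition of the enolate to the aldehyde, which should drain back into the ketol. The enantiomeric purity at C2 is to be assayed after step 11, where C3 is no longer a variable.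

Step 10
Reactants: 15 (2S,3R)-3-[5-bromo-2-(methoxymethoxy)phenyl]-3-hydroxy-7-(methoxymethoxy)-2-[4-(methoxymethoxy)phenyl]chroman-4-one
Product: 16 (2S,3R)-3-[5-ethenyl-2-(methoxymethoxy)phenyl]-3-hydroxy-7-(methoxymethoxy)-2-[4-(methoxymethoxy)phenyl]chroman-4-one
Conditions: CH2=CHSnBu3, Pd(PPh3)4 (5 mol %), toluene, 100 °C
Reagents that add atoms: tributyl(vinyl)stannane, C=C[Sn](CCCC)(CCCC)CCCC
Why: Stille coupling (oxidative addition of zerovalent palladium into the aryl bromide, vinyl transfer from tin, reductive elimination) needs no base, and C2 cannot epimerise at this stage because C3 is quaternary.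

Step 11
Reactants: 16 (2S,3R)-3-[5-ethenyl-2-(methoxymethoxy)phenyl]-3-hydroxy-7-(methoxymethoxy)-2-[4-(methoxymethoxy)phenyl]chroman-4-one
Product: 17 (2R,3S)-3-[5-ethenyl-2-(methoxymethoxy)phenyl]-7-(methoxymethoxy)-2-[4-(methoxymethoxy)phenyl]chroman-4-one
Conditions: SmI2 (2.5 equiv), THF–MeOH (4:1), −78 °C; aq. NH4Cl; silica gel
Reagents that add atoms: none
Why: Reductive cleavage of an α-hydroxy ketone by SmI2, in which two single-electron transfers to the C4 carbonyl expel the C3 hydroxyl, methanol protonates the samarium enolate at −78 °C before the ring aryloxide can leave, and C3 then settles through the enol into the trans (2R,3S) arrangement with both aryl groups equatorial while C2 is untouched (the CIP descriptor at C2 changes only because C3 loses its oxygen).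

Step 12
Reactants: 12 2,4-dihydroxybenzaldehyde
Product: 18 2,4-bis(methoxymethoxy)benzaldehyde
Conditions: NaH (2.5 equiv), MOMCl (2.6 equiv), DMF, 0 °C to rt
Reagents that add atoms: chloromethyl methyl ether, COCCl
Why: Double Williamson etherification, with NaH needed to ionise the hydrogen-bonded 2-hydroxyl as well as the 4-hydroxyl.

Step 13
Reactants: 18 2,4-bis(methoxymethoxy)benzaldehyde
Product: 19 racemic 1-[2,4-bis(methoxymethoxy)phenyl]prop-2-en-1-ol
Conditions: CH2=CHMgBr, THF, −78 to 0 °C; aq. NH4Cl
Reagents that add atoms: vinylmagnesium bromide, C=C[Mg]Br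
Why: Grignard 1,2-addition to the aldehyde gives the allylic alcohol, whose stereocentre is removed in the next step.

Step 14
Reactants: 19 racemic 1-[2,4-bis(methoxymethoxy)phenyl]prop-2-en-1-ol
Product: 20 1-[2,4-bis(methoxymethoxy)phenyl]prop-2-en-1-one
Conditions: activated MnO2 (excess), CH2Cl2, rt; used at once
Reagents that add atoms: none
Why: MnO2 oxidation of an alcohol that is both allylic and benzylic is selective and neutral, and immediate use of the enone forestalls its polymerisation.

Step 15
Reactants: 17 (2R,3S)-3-[5-ethenyl-2-(methoxymethoxy)phenyl]-7-(methoxymethoxy)-2-[4-(methoxymethoxy)phenyl]chroman-4-one; 20 1-[2,4-bis(methoxymethoxy)phenyl]prop-2-en-1-one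
Product: 21 (2R,3S)-3-{5-[(E)-3-[2,4-bis(methoxymethoxy)phenyl]-3-oxoprop-1-en-1-yl]-2-(methoxymethoxy)phenyl}-7-(methoxymethoxy)-2-[4-(methoxymethoxy)phenyl]chroman-4-one
Conditions: 20 (3 equiv), second-generation Hoveyda–Grubbs catalyst RuCl2(1,3-dimesitylimidazolidin-2-ylidene)(=CH-C6H4-2-O-i-Pr) (5 mol %), CH2Cl2, 40 °C
Reagents that add atoms: none
Why: Olefin cross-metathesis of a styrene with an electron-poor vinyl ketone used in excess should favour the cross product and give the (E)-enone under thermodynamic control, and because no base is present the C3 enolate that would open the ring is never formed.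

Step 16
Reactants: 21 (2R,3S)-3-{5-[(E)-3-[2,4-bis(methoxymethoxy)phenyl]-3-oxoprop-1-en-1-yl]-2-(methoxymethoxy)phenyl}-7-(methoxymethoxy)-2-[4-(methoxymethoxy)phenyl]chroman-4-one
Product: 22 (2R,3S)-3-{5-[(E)-3-(2,4-dihydroxyphenyl)-3-oxoprop-1-en-1-yl]-2-hydroxyphenyl}-7-hydroxy-2-(4-hydroxyphenyl)chroman-4-one
Conditions: 3 M aq. HCl, MeOH–THF (1:1), rt to 40 °C, stopped at full deprotection
Reagents that add atoms: none
Why: Acid-catalysed acetal solvolysis should remove all five MOM groups, C2 of the chromanone is not labilised by dilute acid, and any cis material equilibrates at C3 through the enol to the trans isomer.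

**Compound list**

1 | 5-bromosalicylic acid | OC(=O)c1cc(Br)ccc1O | starting material
2 | 5-bromo-2-hydroxy-N-methoxy-N-methylbenzamide | CON(C)C(=O)c1cc(Br)ccc1O | intermediate
3 | 5-bromo-N-methoxy-2-(methoxymethoxy)-N-methylbenzamide | CON(C)C(=O)c1cc(Br)ccc1OCOC | intermediate
4 | 4-hydroxybenzyl alcohol | OCc1ccc(O)cc1 | starting material
5 | [4-(methoxymethoxy)phenyl]methanol | COCOc1ccc(CO)cc1 | intermediate
6 | 4-(methoxymethoxy)benzyl methanesulfonate | COCOc1ccc(COS(C)(=O)=O)cc1 | intermediate
7 | 1-(chloromethyl)-4-(methoxymethoxy)benzene | COCOc1ccc(CCl)cc1 | intermediate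
8 | [4-(methoxymethoxy)benzyl]magnesium chloride | COCOc1ccc(C[Mg]Cl)cc1 | intermediate
9 | 1-[5-bromo-2-(methoxymethoxy)phenyl]-2-[4-(methoxymethoxy)phenyl]ethan-1-one | COCOc1ccc(CC(=O)c2cc(Br)ccc2OCOC)cc1 | intermediate
10 | (Z)-{1-[5-bromo-2-(methoxymethoxy)phenyl]-2-[4-(methoxymethoxy)phenyl]ethenyl}oxy(trimethyl)silane | COCOc1ccc(/C=C(\O[Si](C)(C)C)c2cc(Br)ccc2OCOC)cc1 | intermediate
11 | racemic 2-bromo-1-[5-bromo-2-(methoxymethoxy)phenyl]-2-[4-(methoxymethoxy)phenyl]ethan-1-one | COCOc1ccc(C(Br)C(=O)c2cc(Br)ccc2OCOC)cc1 | intermediate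
12 | 2,4-dihydroxybenzaldehyde | O=Cc1ccc(O)cc1O | starting material
13 | 2-hydroxy-4-(methoxymethoxy)benzaldehyde | COCOc1ccc(C=O)c(O)c1 | intermediate
14 | racemic 2-{2-[5-bromo-2-(methoxymethoxy)phenyl]-1-[4-(methoxymethoxy)phenyl]-2-oxoethoxy}-4-(methoxymethoxy)benzaldehyde | O=Cc1ccc(OCOC)cc1OC(C(=O)c1cc(Br)ccc1OCOC)c1ccc(OCOC)cc1 | intermediate
15 | (2S,3R)-3-[5-bromo-2-(methoxymethoxy)phenyl]-3-hydroxy-7-(methoxymethoxy)-2-[4-(methoxymethoxy)phenyl]chroman-4-one | Brc1ccc(OCOC)c([C@]2(O)C(=O)c3ccc(OCOC)cc3O[C@H]2c2ccc(OCOC)cc2)c1 | intermediate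
16 | (2S,3R)-3-[5-ethenyl-2-(methoxymethoxy)phenyl]-3-hydroxy-7-(methoxymethoxy)-2-[4-(methoxymethoxy)phenyl]chroman-4-one | C=Cc1ccc(OCOC)c([C@]2(O)C(=O)c3ccc(OCOC)cc3O[C@H]2c2ccc(OCOC)cc2)c1 | intermediate
17 | (2R,3S)-3-[5-ethenyl-2-(methoxymethoxy)phenyl]-7-(methoxymethoxy)-2-[4-(methoxymethoxy)phenyl]chroman-4-one | C=Cc1ccc(OCOC)c([C@@H]2C(=O)c3ccc(OCOC)cc3O[C@H]2c2ccc(OCOC)cc2)c1 | intermediate
18 | 2,4-bis(methoxymethoxy)benzaldehyde | COCOc1ccc(C=O)c(OCOC)c1 | intermediate
19 | racemic 1-[2,4-bis(methoxymethoxy)phenyl]prop-2-en-1-ol | C=CC(O)c1ccc(OCOC)cc1OCOC | intermediate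
20 | 1-[2,4-bis(methoxymethoxy)phenyl]prop-2-en-1-one | C=CC(=O)c1ccc(OCOC)cc1OCOC | intermediate
21 | (2R,3S)-3-{5-[(E)-3-[2,4-bis(methoxymethoxy)phenyl]-3-oxoprop-1-en-1-yl]-2-(methoxymethoxy)phenyl}-7-(methoxymethoxy)-2-[4-(methoxymethoxy)phenyl]chroman-4-one | O=C(/C=C/c1ccc(OCOC)c([C@@H]2C(=O)c3ccc(OCOC)cc3O[C@H]2c2ccc(OCOC)cc2)c1)c1ccc(OCOC)cc1OCOC | intermediate
22 | (2R,3S)-3-{5-[(E)-3-(2,4-dihydroxyphenyl)-3-oxoprop-1-en-1-yl]-2-hydroxyphenyl}-7-hydroxy-2-(4-hydroxyphenyl)chroman-4-one | O=C(/C=C/c1ccc(O)c([C@@H]2C(=O)c3ccc(O)cc3O[C@H]2c2ccc(O)cc2)c1)c1ccc(O)cc1O | target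

**Step count**

Total steps: 16. Longest linear sequence: 10 steps (1 → 2 → 3 → 9 → 11 → 14 → 15 → 16 → 17 → 21 → 22).

**Steps most likely to fail**

Step 9. The carbene may discriminate poorly between the two interconverting enantiomers of 14, or pass the ketone face selection on to C2 only weakly, which would leave low enantiomeric purity at C2. Enolate aldol chemistry may also consume the keto aldehyde faster than the ring closes. The fallback sets out from 14 and uses the established intramolecular aldehyde–ketone benzoin without any demand on enantiomer selection. The achiral precatalyst 2-(pentafluorophenyl)-6,7-dihydro-5H-pyrrolo[2,1-c][1,2,4]triazol-2-ium tetrafluoroborate with Et3N in toluene at rt should give racemic 3-[5-bromo-2-(methoxymethoxy)phenyl]-3-hydroxy-7-(methoxymethoxy)-2-[4-(methoxymethoxy)phenyl]chroman-4-one F1. Preparative supercritical-fluid chromatography on a polysaccharide chiral stationary phase then separates the (2S)-configured material; both C3 epimers are pooled if they arise. The fallback comes back to the route at 15.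

Step 11. Electron transfer to the hindered free tertiary ketol may be sluggish. The samarium enolate may expel the ring aryloxide, opening the ring to the 2'-hydroxy-α-arylchalcone and losing C2. Excess reductant may also attack the C4 ketone. The fallback sets out from 16. Acetylation (Ac2O, DMAP, Et3N, CH2Cl2, 40 °C) should give (2S,3R)-3-[5-ethenyl-2-(methoxymethoxy)phenyl]-7-(methoxymethoxy)-2-[4-(methoxymethoxy)phenyl]-4-oxochroman-3-yl acetate F2. Zinc dust in AcOH–THF at rt then cleaves the α-acyloxy ketone by dissolving-metal reduction in an acidic medium, where the zinc enolate is protonated at once and cannot eliminate the phenoxide. The fallback comes back to the route at 17.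

Step 8. Carbonate may enolise the product as it forms, after which the enolate adds to the neighbouring aldehyde and the adduct can lose the aroyl group towards a 2-arylbenzofuran. Displacement at the hindered secondary bromide may also be slow enough for this to dominate. The fallback sets out from 9. Hydroxylation of the potassium enolate (KN(SiMe3)2, THF, −78 °C; 2-(phenylsulfonyl)-3-phenyloxaziridine) should give racemic 1-[5-bromo-2-(methoxymethoxy)phenyl]-2-hydroxy-2-[4-(methoxymethoxy)phenyl]ethan-1-one F3. Mitsunobu etherification with phenol 13 (PPh3, diisopropyl azodicarboxylate, THF, 0 °C to rt) then forms the O1–C2 ether without carbonate base. The fallback comes back to the route at 14.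

**Further compounds**

F1 | step 9 | racemic 3-[5-bromo-2-(methoxymethoxy)phenyl]-3-hydroxy-7-(methoxymethoxy)-2-[4-(methoxymethoxy)phenyl]chroman-4-one | Brc1ccc(OCOC)c(C2(O)C(=O)c3ccc(OCOC)cc3OC2c2ccc(OCOC)cc2)c1
F2 | step 11 | (2S,3R)-3-[5-ethenyl-2-(methoxymethoxy)phenyl]-7-(methoxymethoxy)-2-[4-(methoxymethoxy)phenyl]-4-oxochroman-3-yl acetate | C=Cc1ccc(OCOC)c([C@]2(OC(C)=O)C(=O)c3ccc(OCOC)cc3O[C@H]2c2ccc(OCOC)cc2)c1
F3 | step 8 | racemic 1-[5-bromo-2-(methoxymethoxy)phenyl]-2-hydroxy-2-[4-(methoxymethoxy)phenyl]ethan-1-one | COCOc1ccc(C(O)C(=O)c2cc(Br)ccc2OCOC)cc1
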